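Kj can pay for more Ze than the west run reads on its plateau, and that gap is the reckoning I use. West is the very flask asked about: Ju binds Qo, QoJu sheds Zo to become Ul, Ul takes up Kj, and KjUl gives Ze and Ju back, while Dw consumes Kj on the side and Ju can decay to Wu or Xi.

| setting | west | north | flask |
|---|---|---|---|
| Qo | 32 mM | 32 mM | 32 mM |
| Kj | 35.2 mM | 70 mM | 35.2 mM |
| Dw | 1.6 mM | 1.6 mM | 1.60 mM |
| Ju | 0.70 µM | 0.70 µM | 0.70 µM |
| temperature | 40 °C | 35 °C | 40 °C |
| remark | the very flask that is asked about, followed so far | run made earlier |  |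
| time |  |  | 8.0 d |

| run | time / h | Ze / % | Qo / % |
|---|---|---|---|
| west | 8.00 | 70.8 | 28.4 |
| west | 20.0 | 83.0 | 19.5 |
| west | 40.0 | 83.4 | 16.2 |
| west | 60.0 | 84.5 | 15.8 |
| west | 96.0 | 84.6 | 15.7 |
| west | 120 | 84.2 | 14.9 |
| north | 1.33 | 18.5 | 80.5 |
| north | 3.00 | 36.8 | 63.3 |
| north | 4.00 | 44.9 | 55.2 |
| north | 6.00 | 59.2 | 41.2 |
| north | 8.00 | 69.0 | 31.4 |

(each reading ± 0.5 percentage points)

- in percentages every species weighs as the Qo in it: one QoJu2 counts as two
- removed Ze is counted in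
- what may be going on: Kj + Ul <-> KjUl; KjUl -> Ju + Ze; Kj + Dw -> KjDw; Qo + Ju <-> QoJu; 2 QoJu <-> QoJu2; QoJu <-> Ul + Zo; Ju -> Wu; Ju -> Xi
- additions bring no volume worth counting

- dusk: change nothing and wait 4.0 d more
- noon: at 8.0 d take out 90% of the Ze then present, then wait 4.0 d
- autumn: at 8.0 d add Kj, 50.0% of the amount charged, then wait 4.0 d
- midnight: at 8.0 d raise the temperature by 15 K, then wait 4.0 d
- winter: at 8.0 d add Ju, 50.0% of the amount charged, then wait 4.0 d

- Ze, in percent of the Qo first charged, at 8.0 d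
- which option adds most Ze ("none" when 2 percentage points or less is all one gets) (dusk / noon / autumn / midnight / winter / none)
- Ze present, with what was taken out counted in, in percent of the Qo first charged, after autumn
- Ze present, with what was taken out counted in, in percent of the Qo first charged, after winter

Each Ze costs one Kj, and each Dw costs one more. My measure is therefore the Kj room, ([Kj] − [Dw]) / [Qo] at the charge, 105%: the Kj left after Dw has taken its whole charge, counted against the Qo charged. I turn the question round: for west to stall on Kj, the room has to lie at or under its plateau. It stands 20 percentage points above the reading of 84.6%. That leaves about 6.53 mM of Kj against 5.02 mM of Qo, so Kj still covers the Qo in the flask.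

Yet Ze gains 70.8% in the first 8.00 h and then 0.8 points between 40.0 h and 120 h, with a scatter of 0.5 points on each reading. Both partners remain, so I read the stall as lost catalyst. I commit to the plateau mean, 84.4%, at 8.0 d. I expect nothing from dusk, noon, autumn or midnight, and a gain from winter, which brings fresh Ju.

The forecast gives 84.5%, 84.5% after autumn and 92% after winter, and it picks winter; its ground reads “The enzyme has died.”

The flask gives 84.6% at 8.0 d. Autumn adds 0 points and ends at 84.6%, while winter adds 6.1 points and ends at 90.7%, so the choice is winter.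

    Kj + Ul ⇌ KjUl (K = 34.0 M⁻¹, k = 1.66 × 10⁵ M⁻¹ min⁻¹, Ea = 43.0 kJ mol⁻¹, ΔH = −14.0 kJ mol⁻¹)
    KjUl → Ju + Ze (k = 25900 min⁻¹, Ea = 51.0 kJ mol⁻¹)
    Kj + Dw → KjDw (k = 97.3 M⁻¹ min⁻¹, Ea = 43.0 kJ mol⁻¹)
    Qo + Ju ⇌ QoJu (K = 6.40 M⁻¹, k = 34500 M⁻¹ s⁻¹, Ea = 20.0 kJ mol⁻¹, ΔH = 15.0 kJ mol⁻¹)
    2 QoJu ⇌ QoJu2, settled at all times (K = 3.70 × 10⁶ M⁻¹, ΔH = 15.0 kJ mol⁻¹)
    QoJu ⇌ Ul + Zo (K = 0.0250 M, k = 1310 min⁻¹, Ea = 74.0 kJ mol⁻¹, ΔH = −15.0 kJ mol⁻¹)
    Ju → Wu (k = 0.00193 min⁻¹, Ea = 227 kJ mol⁻¹)
    Ju → Xi (k = 2.43 × 10⁻⁵ min⁻¹, Ea = 114 kJ mol⁻¹)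
    (constants at 40 °C)

In the flask the room stands 20 points above the Ze, with 18.6% of the Kj still free and Wu holding 98.8% of the catalyst at 192 h. Winter's gain is 6.1 points in the flask as it stands and 0.0061 points in a run without the passing of Ju into Wu. The neighbour flask charged with 21 mM of Kj reads the other way, with Kj as the limiting reagent: its room is 60.6%, its Ze 60.3%, and 0.55% of its Kj remains.

The data come from a simulation for substances that don't exist, and the scatter is random.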